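**Strategy.** Ring C is closed by making the C2–C3 bond. C3 is the carbon α to the C4 ketone, and C2 is a benzylic carbon that carries the ring oxygen O1 and the p-anisyl ring B. The precursor is therefore a ring A α-diazoketone whose neighbouring oxygen carries a 4-methoxybenzyl ether, with prenyl, methoxy and a silyl ether already in place. An enantioselective rhodium-carbene insertion into the doubly activated O–CH2–Ar hydrogen turns what looks like a protecting group into C2 and ring B, and sets the 2S centre under catalyst control.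

Key step: step 5

Remark: the stereodescriptor of the target corresponds to 2S. 2',6'-Dihydroxy-4'-methoxyacetophenone, prenyl bromide and 4-methoxybenzyl alcohol are taken as commercial.

**Step 1**
Reactants: 1 2',6'-dihydroxy-4'-methoxyacetophenone; 2 prenyl bromide (1-bromo-3-methylbut-2-ene)
Product: 3 1-[2,6-dihydroxy-4-methoxy-3-(3-methylbut-2-en-1-yl)phenyl]ethan-1-one
Conditions: KOH (10% aq), 0 °C → rt, then acidify
Reagents that add atoms: none
Why: Nuclear C-alkylation of a phloroglucinol-type phenoxide in water, where the ambident anion reacts at carbon; positions 3 and 5 of 1 are equivalent by symmetry, so only one mono-C-prenyl isomer can form.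

**Step 2**
Reactants: 3 1-[2,6-dihydroxy-4-methoxy-3-(3-methylbut-2-en-1-yl)phenyl]ethan-1-one
Product: 4 1-[2-hydroxy-4-methoxy-3-(3-methylbut-2-en-1-yl)-6-(triisopropylsilyloxy)phenyl]ethan-1-one
Conditions: TIPSCl (1.1 equiv), imidazole, DMF, 0 °C → rt
Reagents that add atoms: triisopropylsilyl chloride, CC(C)[Si](Cl)(C(C)C)C(C)C
Why: Silylation with a bulky chlorosilane should go to the less hindered C6 hydroxyl (flanked by H), while the hydroxyl between acetyl and prenyl stays hydrogen-bonded to the ketone and resists a second silylation.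

**Step 3**
Reactants: 4 1-[2-hydroxy-4-methoxy-3-(3-methylbut-2-en-1-yl)-6-(triisopropylsilyloxy)phenyl]ethan-1-one; 5 4-methoxybenzyl alcohol
Product: 6 1-[4-methoxy-2-[(4-methoxyphenyl)methoxy]-3-(3-methylbut-2-en-1-yl)-6-(triisopropylsilyloxy)phenyl]ethan-1-one
Conditions: PPh3, DIAD, THF, 0 °C → rt
Reagents that add atoms: none
Why: Mitsunobu etherification of the acidic, hydrogen-bonded phenol with a primary benzylic alcohol under neutral conditions that spare the silyl ether and the prenyl alkene.

**Step 4**
Reactants: 6 1-[4-methoxy-2-[(4-methoxyphenyl)methoxy]-3-(3-methylbut-2-en-1-yl)-6-(triisopropylsilyloxy)phenyl]ethan-1-one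
Product: 8 2-diazo-1-[4-methoxy-2-[(4-methoxyphenyl)methoxy]-3-(3-methylbut-2-en-1-yl)-6-(triisopropylsilyloxy)phenyl]ethan-1-one, via trifluoroacetyl diketone 7 (not isolated)
Conditions: LiN(SiMe3)2, THF, −78 °C; CF3CO2CH2CF3; 5% aq HCl work-up; then MsN3, Et3N, H2O (1 equiv), MeCN, rt
Reagents that add atoms: methanesulfonyl azide, CS(=O)(=O)N=[N+]=[N-]; 2,2,2-trifluoroethyl trifluoroacetate, O=C(OCC(F)(F)F)C(F)(F)F (its trifluoroacetyl group is carried only by intermediate 7)
Why: Danheiser detrifluoroacetylative diazo transfer: the kinetic lithium enolate is trifluoroacetylated, and the activated 1,3-diketone 7 takes the diazo group from the sulfonyl azide with loss of the trifluoroacetyl group as the N-acylsulfonamide.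

**Step 5**
Reactants: 8 2-diazo-1-[4-methoxy-2-[(4-methoxyphenyl)methoxy]-3-(3-methylbut-2-en-1-yl)-6-(triisopropylsilyloxy)phenyl]ethan-1-one
Product: 9 (2S)-7-methoxy-2-(4-methoxyphenyl)-8-(3-methylbut-2-en-1-yl)-5-(triisopropylsilyloxy)-2,3-dihydro-4H-chromen-4-one
Conditions: Rh2(BSP)4 (dirhodium tetrakis[N-(phenylsulfonyl)prolinate], 1 mol %; enantiomer selected for the 2S ketone), CH2Cl2, 0 °C → rt, slow addition of 8 at high dilution
Reagents that add atoms: none
Why: The divalent rhodium dimer should decompose the diazoketone with loss of N2 to an electrophilic rhodium carbene at the carbon α to the ketone, which inserts into one benzylic C–H bond of the OCH2Ar group through a concerted, asynchronous three-centre (hydride-shift-like) transition state and so makes the C2–C3 bond. The closest known reaction type is the rhodium carboxylate-catalysed intramolecular C–H insertion of ortho-alkoxyaryl diazoketones to chroman-4-ones, including enantioselective versions with prolinate catalysts. Ring C closes in a 1,6-insertion mode (six-membered ring through C3, C4, C4a, C8a, O1 and C2), because the usual 1,5 position is the oxygen O1 and bears no hydrogen. The new C2 stereocentre is set under catalyst control: the chiral carboxylate pocket selects which of the two enantiotopic benzylic hydrogens is replaced, the prolinate series that leads to 2S being chosen by trial. The step needs C–H insertion to win over oxonium-ylide formation with benzyl shift and over attack at other sites. This should be secured by the doubly activated C–H bond (α-oxygen and p-anisyl), by a rhodium carboxylate rather than a copper catalyst, by the silyl ether at O5 having no C–H bond on the atom attached to oxygen, and by the prenyl group being meta to the ketone-bearing carbon and so out of reach.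

**Step 6**
Reactants: 9 (2S)-7-methoxy-2-(4-methoxyphenyl)-8-(3-methylbut-2-en-1-yl)-5-(triisopropylsilyloxy)-2,3-dihydro-4H-chromen-4-one
Product: 10 flowerine, (2S)-5-hydroxy-7-methoxy-2-(4-methoxyphenyl)-8-(3-methylbut-2-en-1-yl)-2,3-dihydro-4H-chromen-4-one
Conditions: n-Bu4NF, AcOH (1:1), THF, 0 °C
Reagents that add atoms: none
Why: Fluoride cleavage of an aryl silyl ether, buffered with acetic acid so that no phenoxide base is present to open ring C by a retro-oxa-Michael reaction, which should keep the 2S centre intact.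

**Compound list**
1 | 2',6'-dihydroxy-4'-methoxyacetophenone | CC(=O)c1c(O)cc(OC)cc1O | starting material
2 | prenyl bromide (1-bromo-3-methylbut-2-ene) | CC(C)=CCBr | starting material
3 | 1-[2,6-dihydroxy-4-methoxy-3-(3-methylbut-2-en-1-yl)phenyl]ethan-1-one | CC(=O)c1c(O)cc(OC)c(CC=C(C)C)c1O | intermediate
4 | 1-[2-hydroxy-4-methoxy-3-(3-methylbut-2-en-1-yl)-6-(triisopropylsilyloxy)phenyl]ethan-1-one | CC(=O)c1c(O[Si](C(C)C)(C(C)C)C(C)C)cc(OC)c(CC=C(C)C)c1O | intermediate
5 | 4-methoxybenzyl alcohol | COc1ccc(CO)cc1 | starting material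
6 | 1-[4-methoxy-2-[(4-methoxyphenyl)methoxy]-3-(3-methylbut-2-en-1-yl)-6-(triisopropylsilyloxy)phenyl]ethan-1-one | CC(=O)c1c(O[Si](C(C)C)(C(C)C)C(C)C)cc(OC)c(CC=C(C)C)c1OCc1ccc(OC)cc1 | intermediate
7 | 4,4,4-trifluoro-1-[4-methoxy-2-[(4-methoxyphenyl)methoxy]-3-(3-methylbut-2-en-1-yl)-6-(triisopropylsilyloxy)phenyl]butane-1,3-dione (not isolated) | O=C(CC(=O)C(F)(F)F)c1c(O[Si](C(C)C)(C(C)C)C(C)C)cc(OC)c(CC=C(C)C)c1OCc1ccc(OC)cc1 | intermediate
8 | 2-diazo-1-[4-methoxy-2-[(4-methoxyphenyl)methoxy]-3-(3-methylbut-2-en-1-yl)-6-(triisopropylsilyloxy)phenyl]ethan-1-one | [N-]=[N+]=CC(=O)c1c(O[Si](C(C)C)(C(C)C)C(C)C)cc(OC)c(CC=C(C)C)c1OCc1ccc(OC)cc1 | intermediate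
9 | (2S)-7-methoxy-2-(4-methoxyphenyl)-8-(3-methylbut-2-en-1-yl)-5-(triisopropylsilyloxy)-2,3-dihydro-4H-chromen-4-one | COc1ccc([C@@H]2CC(=O)c3c(O[Si](C(C)C)(C(C)C)C(C)C)cc(OC)c(CC=C(C)C)c3O2)cc1 | intermediate
10 | flowerine, (2S)-5-hydroxy-7-methoxy-2-(4-methoxyphenyl)-8-(3-methylbut-2-en-1-yl)-2,3-dihydro-4H-chromen-4-one | COc1ccc([C@@H]2CC(=O)c3c(O)cc(OC)c(CC=C(C)C)c3O2)cc1 | target

**Step count and risks**
Total steps: 6. Longest linear sequence: 6 steps (from 1).

Steps most likely to fail:

1. Step 5. The carbene may be diverted to the ether oxygen (oxonium ylide, then [1,2]-benzyl shift to a benzofuranone skeleton), or the catalyst may discriminate poorly between the two enantiotopic benzylic hydrogens. The fallback sets out from 4 and gives up the carbene closure for a late aryl transfer. Heating 4 with N,N-dimethylformamide dimethyl acetal in toluene should give the enaminone (E)-3-(dimethylamino)-1-[2-hydroxy-4-methoxy-3-(3-methylbut-2-en-1-yl)-6-(triisopropylsilyloxy)phenyl]prop-2-en-1-one F1. Warming F1 in AcOH should cyclise it, with loss of dimethylamine, to 7-methoxy-8-(3-methylbut-2-en-1-yl)-5-(triisopropylsilyloxy)-4H-chromen-4-one F2. Asymmetric conjugate addition of 4-methoxyphenylboronic acid to F2 (Pd(OCOCF3)2, t-BuPyOx in the enantiomeric form that delivers 2S, NH4PF6, H2O, ClCH2CH2Cl, 60 °C) should then give 9, where the route is rejoined before step 6.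

2. Step 1. O-alkylation and double alkylation of the ambident phenoxide may outrun mono-C-alkylation. The fallback sets out from 1. Mitsunobu etherification with 3-methylbut-2-en-1-ol (PPh3, DIAD, THF) should give the mono-ether 1-[2-hydroxy-4-methoxy-6-(3-methylbut-2-en-1-yloxy)phenyl]ethan-1-one F3. A tandem Claisen–Cope (para-Claisen) rearrangement of F3 (Eu(fod)3, CHCl3, 60 °C, or N,N-diethylaniline at about 200 °C) should move the prenyl group to the ring carbon and return to the route at 3.

3. Step 2. The silyl chloride may not distinguish well enough between the two phenols, giving both regioisomeric silyl ethers. The fallback sets out from 1, fixes the regiochemistry by construction and bypasses step 1 as well: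
   - Silylation of symmetric 1 (TIPSCl, imidazole, DMF) should give 1-[2-hydroxy-4-methoxy-6-(triisopropylsilyloxy)phenyl]ethan-1-one F4.
   - Copper-catalysed O-alkylation of the remaining phenol with 3-chloro-3-methylbut-1-yne (CuCl2 cat., DBU, MeCN, 0 °C) should give 1-[4-methoxy-2-(2-methylbut-3-yn-2-yloxy)-6-(triisopropylsilyloxy)phenyl]ethan-1-one F5.
   - Semi-hydrogenation (H2, Pd/CaCO3 poisoned with Pb(OAc)2, quinoline, EtOAc) should give 1-[4-methoxy-2-(2-methylbut-3-en-2-yloxy)-6-(triisopropylsilyloxy)phenyl]ethan-1-one F6.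
   - Aromatic Claisen rearrangement of F6 in toluene at 110 °C should place the prenyl group on the only free ortho carbon and free the adjacent hydroxyl, which is 4, where the route is rejoined before step 3.

**Further compounds**
F1 | step 5 | (E)-3-(dimethylamino)-1-[2-hydroxy-4-methoxy-3-(3-methylbut-2-en-1-yl)-6-(triisopropylsilyloxy)phenyl]prop-2-en-1-one | CN(C)/C=C/C(=O)c1c(O[Si](C(C)C)(C(C)C)C(C)C)cc(OC)c(CC=C(C)C)c1O
F2 | step 5 | 7-methoxy-8-(3-methylbut-2-en-1-yl)-5-(triisopropylsilyloxy)-4H-chromen-4-one | COc1cc(O[Si](C(C)C)(C(C)C)C(C)C)c2c(=O)ccoc2c1CC=C(C)C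
F3 | step 1 | 1-[2-hydroxy-4-methoxy-6-(3-methylbut-2-en-1-yloxy)phenyl]ethan-1-one | CC(=O)c1c(O)cc(OC)cc1OCC=C(C)C
F4 | step 2 | 1-[2-hydroxy-4-methoxy-6-(triisopropylsilyloxy)phenyl]ethan-1-one | CC(=O)c1c(O)cc(OC)cc1O[Si](C(C)C)(C(C)C)C(C)C
F5 | step 2 | 1-[4-methoxy-2-(2-methylbut-3-yn-2-yloxy)-6-(triisopropylsilyloxy)phenyl]ethan-1-one | CC(=O)c1c(OC(C)(C)C#C)cc(OC)cc1O[Si](C(C)C)(C(C)C)C(C)C
F6 | step 2 | 1-[4-methoxy-2-(2-methylbut-3-en-2-yloxy)-6-(triisopropylsilyloxy)phenyl]ethan-1-one | CC(=O)c1c(OC(C)(C)C=C)cc(OC)cc1O[Si](C(C)C)(C(C)C)C(C)C
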